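**The balance.** Whatever happens in a run, what was charged as substrate stays counted, and the last autumn row adds up to 98.7%, so you may read the substrate lost as the substrate turned into target and side product.

all flasks: initiator 10 mM

| flask | substrate | reagent | transfer agent | remark | time |
|---|---|---|---|---|---|
| autumn | 0.14 M | 0.15 M | 0.10 M | run made earlier |  |
| dusk | 0.22 M | 0.15 M | 0.10 M | run made earlier |  |
| flask | 0.10 M | 0.150 M | 0.100 M |  | 2.5 d |

| run | time / h | substrate / % | side product / % | target / % | first chain carrier / % |
|---|---|---|---|---|---|
| autumn | 6.00 | 73.9 | 6.0 | 19.8 | 0.9 |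
| autumn | 15.0 | 62.3 | 10.0 | 27.8 | 0 |
| autumn | 30.0 | 60.7 | 11.3 | 28.6 | 0 |
| autumn | 50.0 | 59.7 | 9.3 | 29.3 | 0.4 |
| dusk | 6.00 | 80.2 | 7.0 | 12.5 | 2.4 |
| dusk | 15.0 | 74.1 | 7.8 | 17.9 | 0 |
| dusk | 30.0 | 71.4 | 7.3 | 19.2 | 0 |
| dusk | 50.0 | 71.6 | 6.0 | 19.4 | 0 |

(readings scatter by 1 percentage point)

* the species in which most of what was charged as substrate, at 2.5 d sits (side product / substrate / target / first chain carrier)
* the largest share itself, whichever of these holds it, in percent of the substrate charged

**The stall.** In the autumn run c(substrate) reads 60.7% at 30.0 h and 59.7% at 50.0 h, a step within the scatter of 1 percentage point, so I take the mean of these last two readings in each run as its end, and since 2.5 d lies beyond the last reading, I expect this flask to have stalled too.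

**Molar reckoning.** Those means give 0.0557 M consumed in the autumn run and 0.0627 M in the dusk run, so you see that a much larger charge consumes hardly more. A straight line through both gives 0.0522 M for this flask, which leaves 47.8%.

**Weak link.** That line keeps a positive consumption as the charge shrinks towards nothing, yet an empty flask consumes nothing, so I bend it into a power of the charge, with exponent 0.261. This gives the flask a capacity, the molar amount of substrate consumed before the stall, of 0.0510 M, and I commit to 49.0% left.

**The forecast.** It names substrate at 48%, a little below my figure, on the ground that the near-equal amounts “suggests a fixed capacity, probably the initiator burning out”.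

**The flask.**

    initiator → 2 initiating radical (k = 5.74 × 10⁻⁵ s⁻¹)
    substrate + initiating radical → capped initiator + first chain carrier (k = 31800 M⁻¹ s⁻¹)
    reagent + first chain carrier → target + second chain carrier (k = 946 M⁻¹ s⁻¹)
    substrate + second chain carrier → by-product + first chain carrier (k = 563 M⁻¹ s⁻¹)
    transfer agent + first chain carrier → side product + idle radical (kL = 400 M⁻¹ s⁻¹)
    2 idle radical → ended radicals (k = 6.00 × 10⁷ M⁻¹ s⁻¹)
    2 second chain carrier → ended chains A (k = 3.30 × 10⁸ M⁻¹ s⁻¹)
    2 first chain carrier → ended chains B (k = 2.00 × 10⁸ M⁻¹ s⁻¹)
    target → over-reaction product (k = 4.86 × 10⁻⁸ s⁻¹)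
    reagent ⇌ dormant form (K = 0.230, k = 2.18 × 10⁻⁵ s⁻¹)

The flask holds most in substrate, at 51.3%, ahead of target at 35.0%, so its capacity was 0.0487 M against the 0.0510 M reckoned. The initiator's half-life of 0.14 d at 0.147 d is far shorter than the 2.5 d, initiator stands at 0% of its charge at the end, and substrate reads 51.4% at 1.25 d and 51.3% at 25.0 d. For the forecast to be wrong, a run would have to show target overtaking substrate or the share moving out of its margin, and initiator is the setting to try: in this flask, with all else held, 11.5 mM of initiator moves the end substrate by 5 points, and the neighbour flask with 0.040 M of initiator ends with substrate at 0% and target leading at 66.8%.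

All runs come from a simulation for an exercise, and the scatter is random.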